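Ring A (C1, C10, C11, C12, C13, C14) carries the C14 oxygen and the exocyclic C11=C20 methylene in a 1,4-relationship across two bare methylenes, C12 and C13: the retron of an aldehyde, a terminal alkyne and ethylene. A rhodium-catalysed hydroacylative [4+2] annulation of the acyclic 4-alkynal 6 (three steps from an organocatalytic Michael addition that sets C10) with ethylene closes ring A, forming C11–C12 and C13–C14 at once. The resulting ketone 8 relays stereochemistry: enolate aldol (C1, C2), directed reduction (C14), lactone-enolate aldol (C8, C9), then Nozaki–Hiyama–Kishi closure of the ten-membered ring at C6–C7, lactone transposition, alkyne semi-reduction and acetylation.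

Key step: step 4

Remark on numbering: carbon numbers follow the target skeleton. Ring A = C1, C10–C14; ten-membered ring = C1–C10; C15 = methyl on C1; C16 = CH2O on C5; lactone = O–C7, C8, C17 (methyl C18), C19 (carbonyl); C20 = exocyclic CH2 on C11. TBS = tert-butyldimethylsilyl, TES = triethylsilyl, PMB = 4-methoxybenzyl.

Assumption: 1, 2, 7, 9, 12 and 16 are bought. The methyl-bearing carbon α to the carbonyl in 3–8 (later C1) is drawn as the expected epimer; it is planarised in step 12, so only C10 has to be set in step 1.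

Step 1
Reactants: 1 3-((4-methoxybenzyl)oxy)propanal; 2 (E)-1-nitroprop-1-ene
Product: 3 (2S,3R)-2-(((4-methoxybenzyl)oxy)methyl)-3-methyl-4-nitrobutanal
Conditions: (S)-α,α-diphenylprolinol trimethylsilyl ether (10 mol %), 4-nitrophenol (10 mol %), toluene, 0 to 20 °C
Reagents that add atoms: none
Why: Organocatalytic Michael addition through the E-enamine of 1, whose bulky diarylsiloxymethyl group shields one face so that 2 should add through the synclinal open transition state to give the syn adduct and fix the future C10 (aldehyde α-carbon) in the required absolute sense.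

Step 2
Reactants: 3 (2S,3R)-2-(((4-methoxybenzyl)oxy)methyl)-3-methyl-4-nitrobutanal
Product: 4 1-((((2R,3R)-2-ethynyl-3-methyl-4-nitrobutyl)oxy)methyl)-4-methoxybenzene
Conditions: dimethyl (1-diazo-2-oxopropyl)phosphonate, K2CO3, MeOH, 0 °C
Reagents that add atoms: dimethyl (1-diazo-2-oxopropyl)phosphonate CC(=O)C(=[N+]=[N-])P(=O)(OC)OC
Why: Seyferth–Gilbert homologation (Ohira–Bestmann form) turns the aldehyde carbon into C11 and adds C20 as the terminal alkyne carbon under carbonate/methanol conditions mild enough to leave the C10 stereocentre untouched.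

Step 3
Reactants: 4 1-((((2R,3R)-2-ethynyl-3-methyl-4-nitrobutyl)oxy)methyl)-4-methoxybenzene
Product: 6 (2R,3R)-3-(((4-methoxybenzyl)oxy)methyl)-2-methylpent-4-ynal, via sodium nitronate 5 (not isolated)
Conditions: NaOMe, MeOH, 0 °C; then aq. TiCl3, NH4OAc buffer (pH 5), 20 °C
Reagents that add atoms: water O
Why: Nef reaction in its titanium trichloride form, in which trivalent titanium reduces the nitronate to the imine that hydrolyses to the C14 aldehyde without affecting the alkyne or the PMB ether; no stereocentre is formed.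

Step 4
Reactants: 6 (2R,3R)-3-(((4-methoxybenzyl)oxy)methyl)-2-methylpent-4-ynal; 7 ethylene
Product: 8 (2R,3R)-3-(((4-methoxybenzyl)oxy)methyl)-2-methyl-4-methylenecyclohexan-1-one
Conditions: [Rh(dppe)]2(BF4)2 (5 mol %; dppe = Ph2PCH2CH2PPh2), ethylene (5 bar), acetone, 40 °C
Reagents that add atoms: none
Why: Proposed new method: cationic monovalent rhodium should insert into the aldehyde C14–H bond of 6, the acyl rhodium hydride should add syn across the tethered C11≡C20 triple bond (hydride to C20, rhodium to C11) to give a five-membered acyl(alkenyl)rhodacycle, ethylene should insert into a Rh–C bond, and C–C reductive elimination should then form C13–C14 and C11–C12, leaving C14 as the ketone and C11=C20 as the exocyclic methylene. The closest known reaction type is the rhodium-catalysed [4+2] annulation of 4-alkynals with alkynes or acrylamides, which runs through the same rhodacycle; ethylene as the two-carbon partner is the untested element. Ring A closes as a formal hydroacylative [4+2] annulation, a six-membered ring released from a seven-membered metallacycle by reductive elimination. No new stereocentre is formed (C14 and C11 are trigonal), the C10 centre from step 1 is not touched, and the epimerisable C1 centre should settle trans to the C10 substituent. The step needs chemoselectivity for ethylene insertion over cyclopentenone formation, ethylene hydroacylation and alkyne oligomerisation; the 4-alkynal geometry, which makes the intramolecular hydrometalation a fast five-membered chelate closure, together with ethylene pressure and the small-bite-angle diphosphine should secure it.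

Step 5
Reactants: 9 tert-butyldimethyl(prop-2-yn-1-yloxy)silane
Product: 10 (Z)-tert-butyldimethyl((2-(tributylstannyl)-3-(trimethylsilyl)allyl)oxy)silane
Conditions: Me3Si–SnBu3, Pd(PPh3)4 (2 mol %), THF, 65 °C
Reagents that add atoms: trimethyl(tributylstannyl)silane CCCC[Sn](CCCC)(CCCC)[Si](C)(C)C
Why: Palladium-catalysed silylstannation of a terminal alkyne, a syn addition that should put tin on the internal carbon (C5) and silicon on the terminal carbon (C6) and so fix the cis relationship behind the 5E geometry.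

Step 6
Reactants: 10 (Z)-tert-butyldimethyl((2-(tributylstannyl)-3-(trimethylsilyl)allyl)oxy)silane
Product: 11 (Z)-tert-butyl((2-iodo-3-(trimethylsilyl)allyl)oxy)dimethylsilane
Conditions: iodine, CH2Cl2, 0 °C
Reagents that add atoms: iodine I-I
Why: Iododestannylation, in which iodine cleaves the C–Sn bond with retention far faster than the C–Si bond and gives the vinyl iodide at C5.

Step 7
Reactants: 11 (Z)-tert-butyl((2-iodo-3-(trimethylsilyl)allyl)oxy)dimethylsilane; 12 3,3-diethoxyprop-1-yne
Product: 13 (E)-tert-butyl((5,5-diethoxy-2-((trimethylsilyl)methylene)pent-3-yn-1-yl)oxy)dimethylsilane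
Conditions: PdCl2(PPh3)2 (3 mol %), CuI (6 mol %), iPr2NH, THF, 20 °C
Reagents that add atoms: none
Why: Sonogashira coupling at the vinyl iodide with retention of geometry attaches C4 (with C3 and the masked C2 aldehyde) cis to the silyl group on C6.

Step 8
Reactants: 13 (E)-tert-butyl((5,5-diethoxy-2-((trimethylsilyl)methylene)pent-3-yn-1-yl)oxy)dimethylsilane
Product: 14 (E)-tert-butyl((5,5-diethoxy-2-(iodomethylene)pent-3-yn-1-yl)oxy)dimethylsilane
Conditions: N-iodosuccinimide, MeCN, 0 °C
Reagents that add atoms: N-iodosuccinimide O=C1CCC(=O)N1I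
Why: Iododesilylation by ipso attack on the vinylsilane through a β-silyl cation should replace silicon by iodine with retention, so that iodine on C6 ends cis to the alkyne (5E).

Step 9
Reactants: 14 (E)-tert-butyl((5,5-diethoxy-2-(iodomethylene)pent-3-yn-1-yl)oxy)dimethylsilane
Product: 15 (E)-4-(((tert-butyldimethylsilyl)oxy)methyl)-5-iodopent-4-en-2-ynal
Conditions: p-TsOH·H2O (cat.), acetone/H2O, 0 to 20 °C
Reagents that add atoms: water O
Why: Acid-catalysed acetal hydrolysis releases the conjugated ynal (C2) under conditions a primary TBS ether tolerates.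

Step 10
Reactants: 16 (R)-4-methyldihydrofuran-2(3H)-one
Product: 18 (3R,4S)-3-hydroxy-4-methyldihydrofuran-2(3H)-one, via potassium enolate 17 (not isolated)
Conditions: KN(SiMe3)2, THF, −78 °C; then 2-(phenylsulfonyl)-3-phenyloxaziridine, −78 °C; aq. NH4Cl
Reagents that add atoms: 2-(phenylsulfonyl)-3-phenyloxaziridine O=S(=O)(c1ccccc1)N1OC1c1ccccc1
Why: Enolate hydroxylation with an N-sulfonyloxaziridine delivers oxygen anti to the C17 methyl group (trans product), although this centre (C8) is planarised again in step 18.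

Step 11
Reactants: 18 (3R,4S)-3-hydroxy-4-methyldihydrofuran-2(3H)-one
Product: 19 (3R,4S)-4-methyl-3-((triethylsilyl)oxy)dihydrofuran-2(3H)-one
Conditions: Et3SiCl, imidazole, CH2Cl2, 0 °C
Reagents that add atoms: chlorotriethylsilane CC[Si](Cl)(CC)CC
Why: Silyl ether formation at the only hydroxyl group gives the α-siloxy lactone donor.

Step 12
Reactants: 8 (2R,3R)-3-(((4-methoxybenzyl)oxy)methyl)-2-methyl-4-methylenecyclohexan-1-one
Product: 20 (S)-((3-(((4-methoxybenzyl)oxy)methyl)-2-methyl-4-methylenecyclohex-1-en-1-yl)oxy)trimethylsilane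
Conditions: iPr2NMgBr, Me3SiCl, Et3N, HMPA, Et2O, 25 °C
Reagents that add atoms: chlorotrimethylsilane C[Si](C)(C)Cl
Why: Thermodynamic silyl enol ether formation, in which the magnesium amide equilibrates the enolates so that the more substituted C14=C1 isomer should dominate, erasing the C1 stereocentre and defining the site of the next C–C bond.

Step 13
Reactants: 20 (S)-((3-(((4-methoxybenzyl)oxy)methyl)-2-methyl-4-methylenecyclohex-1-en-1-yl)oxy)trimethylsilane; 15 (E)-4-(((tert-butyldimethylsilyl)oxy)methyl)-5-iodopent-4-en-2-ynal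
Product: 22 (2S,3S)-2-[(1S,4E)-4-(((tert-butyldimethylsilyl)oxy)methyl)-1-hydroxy-5-iodopent-4-en-2-yn-1-yl]-3-(((4-methoxybenzyl)oxy)methyl)-2-methyl-4-methylenecyclohexan-1-one, via lithium enolate 21 (not isolated)
Conditions: MeLi, THF, 0 °C; then 15, −78 °C; aq. NH4Cl at −78 °C
Reagents that add atoms: none
Why: Directed aldol addition in which the regiodefined tetrasubstituted lithium enolate should add to the ynal through a closed chair transition state on the face anti to the pseudoaxial C10 substituent, so that C2 enters trans to C9 (quaternary C1) and the C1 methyl lies syn to the new C2 hydroxyl (C2).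

Step 14
Reactants: 22 aldol adduct (β-hydroxy ketone)
Product: 23 (1S,2R,3S)-2-[(1S,4E)-4-(((tert-butyldimethylsilyl)oxy)methyl)-1-hydroxy-5-iodopent-4-en-2-yn-1-yl]-3-(((4-methoxybenzyl)oxy)methyl)-2-methyl-4-methylenecyclohexan-1-ol
Conditions: Me4NBH(OAc)3, MeCN/AcOH, −30 °C
Reagents that add atoms: none
Why: Evans–Saksena reduction, in which the C2-bound acetoxyborohydride delivers hydride intramolecularly through a chair transition state, should give the anti-1,3-diol and thus the axial C14 alcohol cis to C2.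

Step 15
Reactants: 23 anti-1,3-diol
Product: 24 bis(tert-butyldimethylsilyl) ether of 23 (silyl ethers at O2 and O14)
Conditions: tert-butyldimethylsilyl triflate, 2,6-lutidine, CH2Cl2, 0 to 20 °C
Reagents that add atoms: tert-butyldimethylsilyl trifluoromethanesulfonate CC(C)(C)[Si](C)(C)OS(=O)(=O)C(F)(F)F
Why: Silyl triflate with a hindered base is reactive enough to silylate both hindered secondary hydroxyl groups.

Step 16
Reactants: 24 bis(tert-butyldimethylsilyl) ether
Product: 25 C9 primary alcohol (24 without the PMB group)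
Conditions: DDQ, CH2Cl2/pH 7 buffer, 0 °C
Reagents that add atoms: none
Why: Oxidative PMB cleavage (benzylic hydride abstraction, hydrolysis of the oxocarbenium ion) frees the C9 hydroxymethyl group without touching silyl ethers, the alkyne or the vinyl iodide.

Step 17
Reactants: 25 C9 primary alcohol
Product: 26 C9 aldehyde
Conditions: Dess–Martin periodinane, NaHCO3, CH2Cl2, 0 °C
Reagents that add atoms: none
Why: Dess–Martin oxidation under buffered, non-basic conditions should give the aldehyde without epimerising C10 or moving the C11=C20 double bond into conjugation.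

Step 18
Reactants: 26 C9 aldehyde; 19 (3R,4S)-4-methyl-3-((triethylsilyl)oxy)dihydrofuran-2(3H)-one
Product: 28 C8–C9 aldol adduct (secondary C9 alcohol on C3 of the 4-methyl-3-(triethylsilyloxy)dihydrofuran-2(3H)-one ring), via lithium enolate 27 (not isolated)
Conditions: 19, LiN(iPr)2, THF, −78 °C; then 26, −78 °C; AcOH in THF at −78 °C
Reagents that add atoms: none
Why: Aldol addition with 1,2-induction, in which the planar lactone enolate should be attacked anti to its C17 methyl group through a closed chair transition state (ring carbon C17 trans to the enolate oxygen), placing C9 trans to that methyl on the new quaternary C8 and the C8 and C9 oxygens syn.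

Step 19
Reactants: 28 C8–C9 aldol adduct
Product: 29 C9 tert-butyldimethylsilyl ether of 28
Conditions: tert-butyldimethylsilyl triflate, 2,6-lutidine, CH2Cl2, −40 to 0 °C
Reagents that add atoms: tert-butyldimethylsilyl trifluoromethanesulfonate CC(C)(C)[Si](C)(C)OS(=O)(=O)C(F)(F)F
Why: Silylation of the C9 hydroxyl blocks retro-aldol cleavage and silyl migration in the following steps.

Step 20
Reactants: 29 C9 silyl ether
Product: 30 C7 N-methoxy-N-methylamide with free C19 hydroxyl
Conditions: MeNH(OMe)·HCl, Me3Al, CH2Cl2, 0 to 20 °C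
Reagents that add atoms: N,O-dimethylhydroxylamine hydrochloride Cl.CNOC
Why: Aluminium amide aminolysis opens the γ-lactone to the C7 amide and frees the C19 hydroxyl; the lactone has no α-hydrogen, so no stereocentre is at risk.

Step 21
Reactants: 30 C7 N-methoxy-N-methylamide
Product: 31 C19 triethylsilyl ether of 30
Conditions: Et3SiCl, imidazole, CH2Cl2, 0 °C
Reagents that add atoms: chlorotriethylsilane CC[Si](Cl)(CC)CC
Why: Silylation of the only free (primary) hydroxyl with a group that can later be removed in the presence of TBS ethers.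

Step 22
Reactants: 31 C19 triethylsilyl ether
Product: 32 C7 aldehyde
Conditions: iBu2AlH, THF, −78 °C
Reagents that add atoms: none
Why: Hydride reduction of the N-methoxy-N-methylamide stops at the chelated hemiaminal and gives the aldehyde on work-up.

Step 23
Reactants: 32 C7 aldehyde
Product: 33 ten-membered-ring 7S allylic alcohol (C6–C7 closed)
Conditions: CrCl2 (excess), NiCl2 (1 mol %), DMSO/THF, 20 °C, high dilution
Reagents that add atoms: none
Why: Nozaki–Hiyama–Kishi macrocyclisation (oxidative addition of C6–I to zerovalent nickel, transmetalation to trivalent chromium, addition of the alkenylchromium to the C7 aldehyde) should close the ten-membered ring with retention of the 5E geometry, and attack anti to the C8–O bond past the smaller C17 branch should give the 7S alcohol.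

Step 24
Reactants: 33 ten-membered-ring allylic alcohol
Product: 34 C7/C19 diol (33 without the primary triethylsilyl group)
Conditions: pyridinium p-toluenesulfonate (cat.), MeOH/CH2Cl2, 0 °C
Reagents that add atoms: none
Why: Mild acid methanolysis removes the primary triethylsilyl ether selectively, since it is cleaved much faster than the tertiary TES ether or the TBS ethers.

Step 25
Reactants: 34 C7/C19 diol
Product: 35 γ-lactone (ring oxygen on C7 and C19 carbonyl; 3,4-didehydro skeleton of the target in protected form)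
Conditions: TEMPO (cat.), PhI(OAc)2, CH2Cl2, 20 °C
Reagents that add atoms: none
Why: Oxoammonium-catalysed oxidative lactonisation oxidises the primary C19 alcohol first, the aldehyde is trapped by the C7 hydroxyl as the lactol, and this is oxidised to the γ-lactone with retention at C7.

Step 26
Reactants: 35 γ-lactone
Product: 36 protected (3Z,5E)-diene
Conditions: Zn(Cu/Ag), MeOH/H2O, 45 °C
Reagents that add atoms: none
Why: Semi-reduction of the conjugated enyne with activated zinc adds two hydrogens cis to the triple bond only, which should give the 3Z alkene and leave C5=C6 and C11=C20 alone.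

Step 27
Reactants: 36 protected (3Z,5E)-diene
Product: 37 pentaol (free hydroxyls at C2 and C8 and C9 and C14 and C16)
Conditions: HF·pyridine, pyridine, THF, 0 to 20 °C
Reagents that add atoms: none
Why: Fluoride cleavage of all five silyl ethers (Si–F bond formation) under buffered acidic conditions that avoid retro-aldol cleavage of the β-hydroxy lactone.

Step 28
Reactants: 37 pentaol
Product: 38 CNP0269068.1 (target)
Conditions: Ac2O, pyridine, DMAP (cat.), CH2Cl2, 0 to 20 °C
Reagents that add atoms: acetic anhydride CC(=O)OC(C)=O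
Why: DMAP-catalysed acylation esterifies the primary and the three secondary hydroxyl groups, whereas the hindered tertiary C8 hydroxyl should stay free.

Compound list
1 | 3-((4-methoxybenzyl)oxy)propanal | O=CCCOCc1ccc(OC)cc1 | starting material
2 | (E)-1-nitroprop-1-ene | C/C=C/[N+](=O)[O-] | starting material
3 | (2S,3R)-2-(((4-methoxybenzyl)oxy)methyl)-3-methyl-4-nitrobutanal | O=C[C@H](COCc1ccc(OC)cc1)[C@@H](C)C[N+](=O)[O-] | intermediate
4 | 1-((((2R,3R)-2-ethynyl-3-methyl-4-nitrobutyl)oxy)methyl)-4-methoxybenzene | C#C[C@H](COCc1ccc(OC)cc1)[C@@H](C)C[N+](=O)[O-] | intermediate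
5 | sodium nitronate of 4 | [Na+].C#C[C@H](COCc1ccc(OC)cc1)[C@@H](C)C=[N+]([O-])[O-] | intermediate
6 | (2R,3R)-3-(((4-methoxybenzyl)oxy)methyl)-2-methylpent-4-ynal | C#C[C@H](COCc1ccc(OC)cc1)[C@@H](C)C=O | intermediate
7 | ethylene | C=C | starting material
8 | (2R,3R)-3-(((4-methoxybenzyl)oxy)methyl)-2-methyl-4-methylenecyclohexan-1-one | C=C1CCC(=O)[C@H](C)[C@H]1COCc2ccc(OC)cc2 | intermediate
9 | tert-butyldimethyl(prop-2-yn-1-yloxy)silane | C#CCO[Si](C)(C)C(C)(C)C | starting material
10 | (Z)-tert-butyldimethyl((2-(tributylstannyl)-3-(trimethylsilyl)allyl)oxy)silane | C[Si](C)(C)/C=C(\[Sn](CCCC)(CCCC)CCCC)CO[Si](C)(C)C(C)(C)C | intermediate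
11 | (Z)-tert-butyl((2-iodo-3-(trimethylsilyl)allyl)oxy)dimethylsilane | C[Si](C)(C)/C=C(\I)CO[Si](C)(C)C(C)(C)C | intermediate
12 | 3,3-diethoxyprop-1-yne | C#CC(OCC)OCC | starting material
13 | (E)-tert-butyl((5,5-diethoxy-2-((trimethylsilyl)methylene)pent-3-yn-1-yl)oxy)dimethylsilane | C[Si](C)(C)/C=C(\C#CC(OCC)OCC)CO[Si](C)(C)C(C)(C)C | intermediate
14 | (E)-tert-butyl((5,5-diethoxy-2-(iodomethylene)pent-3-yn-1-yl)oxy)dimethylsilane | I/C=C(\C#CC(OCC)OCC)CO[Si](C)(C)C(C)(C)C | intermediate
15 | (E)-4-(((tert-butyldimethylsilyl)oxy)methyl)-5-iodopent-4-en-2-ynal | I/C=C(\C#CC=O)CO[Si](C)(C)C(C)(C)C | intermediate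
16 | (R)-4-methyldihydrofuran-2(3H)-one | O=C1OC[C@H](C)C1 | starting material
17 | potassium enolate of 16 | [K+].[O-]C1=C[C@@H](C)CO1 | intermediate
18 | (3R,4S)-3-hydroxy-4-methyldihydrofuran-2(3H)-one | O=C1OC[C@H](C)[C@H]1O | intermediate
19 | (3R,4S)-4-methyl-3-((triethylsilyl)oxy)dihydrofuran-2(3H)-one | O=C1OC[C@H](C)[C@H]1O[Si](CC)(CC)CC | intermediate
20 | (S)-((3-(((4-methoxybenzyl)oxy)methyl)-2-methyl-4-methylenecyclohex-1-en-1-yl)oxy)trimethylsilane | C=C1CCC(O[Si](C)(C)C)=C(C)[C@H]1COCc2ccc(OC)cc2 | intermediate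
21 | lithium (S)-3-(((4-methoxybenzyl)oxy)methyl)-2-methyl-4-methylenecyclohex-1-en-1-olate | [Li+].C=C1CCC([O-])=C(C)[C@H]1COCc2ccc(OC)cc2 | intermediate
22 | (2S,3S)-2-[(1S,4E)-4-(((tert-butyldimethylsilyl)oxy)methyl)-1-hydroxy-5-iodopent-4-en-2-yn-1-yl]-3-(((4-methoxybenzyl)oxy)methyl)-2-methyl-4-methylenecyclohexan-1-one | C=C1CCC(=O)[C@](C)([C@@H](O)C#C/C(CO[Si](C)(C)C(C)(C)C)=C\I)[C@H]1COCc2ccc(OC)cc2 | intermediate
23 | (1S,2R,3S)-2-[(1S,4E)-4-(((tert-butyldimethylsilyl)oxy)methyl)-1-hydroxy-5-iodopent-4-en-2-yn-1-yl]-3-(((4-methoxybenzyl)oxy)methyl)-2-methyl-4-methylenecyclohexan-1-ol | C=C1CC[C@H](O)[C@](C)([C@@H](O)C#C/C(CO[Si](C)(C)C(C)(C)C)=C\I)[C@H]1COCc2ccc(OC)cc2 | intermediate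
24 | bis(tert-butyldimethylsilyl) ether of 23 (at O2 and O14; configuration unchanged) | C=C1CC[C@H](O[Si](C)(C)C(C)(C)C)[C@](C)([C@@H](O[Si](C)(C)C(C)(C)C)C#C/C(CO[Si](C)(C)C(C)(C)C)=C\I)[C@H]1COCc2ccc(OC)cc2 | intermediate
25 | C9 primary alcohol (24 with CH2OH in place of CH2OPMB) | C=C1CC[C@H](O[Si](C)(C)C(C)(C)C)[C@](C)([C@@H](O[Si](C)(C)C(C)(C)C)C#C/C(CO[Si](C)(C)C(C)(C)C)=C\I)[C@H]1CO | intermediate
26 | C9 aldehyde (25 oxidised at C9; C10 configuration unchanged) | C=C1CC[C@H](O[Si](C)(C)C(C)(C)C)[C@](C)([C@@H](O[Si](C)(C)C(C)(C)C)C#C/C(CO[Si](C)(C)C(C)(C)C)=C\I)[C@H]1C=O | intermediate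
27 | lithium enolate of 19 | [Li+].[O-]C1=C(O[Si](CC)(CC)CC)[C@@H](C)CO1 | intermediate
28 | C8–C9 aldol adduct: C9 carbinol joined to the quaternary C8 (OTES) of the 4-methyl lactone, C9 trans to the C17 methyl, C8/C9 oxygens syn | C=C1CC[C@H](O[Si](C)(C)C(C)(C)C)[C@](C)([C@@H](O[Si](C)(C)C(C)(C)C)C#C/C(CO[Si](C)(C)C(C)(C)C)=C\I)[C@H]1[C@H](O)[C@@]2(O[Si](CC)(CC)CC)C(=O)OC[C@@H]2C | intermediate
29 | C9 tert-butyldimethylsilyl ether of 28 | C=C1CC[C@H](O[Si](C)(C)C(C)(C)C)[C@](C)([C@@H](O[Si](C)(C)C(C)(C)C)C#C/C(CO[Si](C)(C)C(C)(C)C)=C\I)[C@H]1[C@H](O[Si](C)(C)C(C)(C)C)[C@@]2(O[Si](CC)(CC)CC)C(=O)OC[C@@H]2C | intermediate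
30 | ring-opened C7 N-methoxy-N-methylamide of 29 with free C19 hydroxyl | C=C1CC[C@H](O[Si](C)(C)C(C)(C)C)[C@](C)([C@@H](O[Si](C)(C)C(C)(C)C)C#C/C(CO[Si](C)(C)C(C)(C)C)=C\I)[C@H]1[C@H](O[Si](C)(C)C(C)(C)C)[C@@](O[Si](CC)(CC)CC)(C(=O)N(C)OC)[C@@H](C)CO | intermediate
31 | C19 triethylsilyl ether of 30 | C=C1CC[C@H](O[Si](C)(C)C(C)(C)C)[C@](C)([C@@H](O[Si](C)(C)C(C)(C)C)C#C/C(CO[Si](C)(C)C(C)(C)C)=C\I)[C@H]1[C@H](O[Si](C)(C)C(C)(C)C)[C@@](O[Si](CC)(CC)CC)(C(=O)N(C)OC)[C@@H](C)CO[Si](CC)(CC)CC | intermediate
32 | C7 aldehyde (31 with CHO in place of the amide) | C=C1CC[C@H](O[Si](C)(C)C(C)(C)C)[C@](C)([C@@H](O[Si](C)(C)C(C)(C)C)C#C/C(CO[Si](C)(C)C(C)(C)C)=C\I)[C@H]1[C@H](O[Si](C)(C)C(C)(C)C)[C@@](O[Si](CC)(CC)CC)(C=O)[C@@H](C)CO[Si](CC)(CC)CC | intermediate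
33 | ten-membered-ring 7S allylic alcohol (3-yne, 5E-ene; all centres as in the target) | C=C1CC[C@H](O[Si](C)(C)C(C)(C)C)[C@]2(C)[C@@H](O[Si](C)(C)C(C)(C)C)C#C/C(CO[Si](C)(C)C(C)(C)C)=C\[C@H](O)[C@@](O[Si](CC)(CC)CC)([C@@H](C)CO[Si](CC)(CC)CC)[C@@H](O[Si](C)(C)C(C)(C)C)[C@@H]12 | intermediate
34 | C7/C19 diol (33 without the primary triethylsilyl group) | C=C1CC[C@H](O[Si](C)(C)C(C)(C)C)[C@]2(C)[C@@H](O[Si](C)(C)C(C)(C)C)C#C/C(CO[Si](C)(C)C(C)(C)C)=C\[C@H](O)[C@@](O[Si](CC)(CC)CC)([C@@H](C)CO)[C@@H](O[Si](C)(C)C(C)(C)C)[C@@H]12 | intermediate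
35 | γ-lactone (O–C7, C19 carbonyl), 3-yne, silyl-protected | C=C1CC[C@H](O[Si](C)(C)C(C)(C)C)[C@]2(C)[C@@H](O[Si](C)(C)C(C)(C)C)C#C/C(CO[Si](C)(C)C(C)(C)C)=C\[C@@H]3OC(=O)[C@H](C)[C@@]3(O[Si](CC)(CC)CC)[C@@H](O[Si](C)(C)C(C)(C)C)[C@@H]12 | intermediate
36 | silyl-protected (3Z,5E)-diene lactone | C=C1CC[C@H](O[Si](C)(C)C(C)(C)C)[C@]2(C)[C@@H](O[Si](C)(C)C(C)(C)C)/C=C\C(CO[Si](C)(C)C(C)(C)C)=C/[C@@H]3OC(=O)[C@H](C)[C@@]3(O[Si](CC)(CC)CC)[C@@H](O[Si](C)(C)C(C)(C)C)[C@@H]12 | intermediate
37 | pentaol (2,8,9,14,16-pentahydroxy compound) | C=C1CC[C@H](O)[C@]2(C)[C@@H](O)/C=C\C(CO)=C/[C@@H]3OC(=O)[C@H](C)[C@@]3(O)[C@@H](O)[C@@H]12 | intermediate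
38 | CNP0269068.1: (1R,2S,3Z,5E,7S,8S,9S,10S,14S,17R)-2,9,14,16-tetraacetoxy-8-hydroxy-11(20)-methylene lactone | C=C1CC[C@H](OC(C)=O)[C@]2(C)[C@@H](OC(C)=O)/C=C\C(COC(C)=O)=C/[C@@H]3OC(=O)[C@H](C)[C@@]3(O)[C@@H](OC(C)=O)[C@@H]12 | target

Total step count: 28 (steps 5–9 make ynal 15, steps 10–11 make lactone 19).
Longest linear sequence: 21 steps (steps 1–4 and 12–28).

Steps most likely to fail

1. Step 4 (proposed new method). Ethylene may fail to insert into the acyl(alkenyl)rhodacycle, so that intramolecular hydroacylation to a cyclopentenone, hydroacylation of ethylene or alkyne oligomerisation takes over; the rhodium hydride may also isomerise the exocyclic alkene. The fallback uses known chemistry, sets out from 6 and comes back at 8. Addition of CH2=CHMgBr (THF, −78 °C) should give the allylic alcohol (4R,5R)-5-(((4-methoxybenzyl)oxy)methyl)-4-methylhept-1-en-6-yn-3-ol F1. Dess–Martin oxidation should give the vinyl ketone (4R,5R)-5-(((4-methoxybenzyl)oxy)methyl)-4-methylhept-1-en-6-yn-3-one F2. Bu3SnH/AIBN (benzene, 80 °C, slow addition) should add a stannyl radical to C20, and the C11 vinyl radical should close 6-endo onto the enone terminus C12 to give the stannylmethylene ketone (2R,3R)-3-(((4-methoxybenzyl)oxy)methyl)-2-methyl-4-((tributylstannyl)methylene)cyclohexan-1-one F3. Protodestannylation (TsOH·H2O, CH2Cl2) should then give 8.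

2. Step 23. Strain in the ten-membered enyne may slow the intramolecular addition, so that reduction of the vinyl iodide or intermolecular coupling competes, and the facial selectivity at C7 may be poor. The fallback sets out from 31 and comes back at 33. Iodine–lithium exchange (t-BuLi, THF/Et2O, −95 °C, high dilution) followed by intramolecular acylation of the vinyllithium by the N-methoxy-N-methylamide should give the macrocyclic C7 enone F4. Corey–Bakshi–Shibata reduction ((R)-2-methyl-CBS-oxazaborolidine, BH3·SMe2, −30 °C) should then set C7 under reagent control, with the quaternary C8 side as the large group, and give 33.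

3. Step 18. The addition joins a tetrasubstituted enolate to a hindered α-branched aldehyde, so slow addition, retro-aldol cleavage or enolisation of 26 (loss of C10 integrity) may result. The fallback sets out from 26 and comes back at 28. Pinnick oxidation (NaClO2, NaH2PO4, 2-methylbut-2-ene, t-BuOH/H2O) should give the C9 carboxylic acid F5. 1,1'-Carbonyldiimidazole (THF) should give the C9 acyl imidazole F6. Irreversible C-acylation of lithium enolate 27 (from 19 and LiN(iPr)2, −78 °C), again anti to the C17 methyl, should give the C9 keto lactone F7. Chelation-controlled reduction with Zn(BH4)2 (Et2O, −20 °C) should then give 28; the C9 configuration from this reduction would have to be confirmed.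

Further compounds
F1 | step 4 | (4R,5R)-5-(((4-methoxybenzyl)oxy)methyl)-4-methylhept-1-en-6-yn-3-ol (both carbinol epimers) | C#C[C@H](COCc1ccc(OC)cc1)[C@@H](C)C(O)C=C
F2 | step 4 | (4R,5R)-5-(((4-methoxybenzyl)oxy)methyl)-4-methylhept-1-en-6-yn-3-one | C#C[C@H](COCc1ccc(OC)cc1)[C@@H](C)C(=O)C=C
F3 | step 4 | (2R,3R)-3-(((4-methoxybenzyl)oxy)methyl)-2-methyl-4-((tributylstannyl)methylene)cyclohexan-1-one | CCCC[Sn](CCCC)(CCCC)C=C1CCC(=O)[C@H](C)[C@H]1COCc2ccc(OC)cc2
F4 | step 23 | macrocyclic C7 enone (33 with C7 ketone) | C=C1CC[C@H](O[Si](C)(C)C(C)(C)C)[C@]2(C)[C@@H](O[Si](C)(C)C(C)(C)C)C#C/C(CO[Si](C)(C)C(C)(C)C)=C\C(=O)[C@@](O[Si](CC)(CC)CC)([C@@H](C)CO[Si](CC)(CC)CC)[C@@H](O[Si](C)(C)C(C)(C)C)[C@@H]12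
F5 | step 18 | C9 carboxylic acid (26 oxidised) | C=C1CC[C@H](O[Si](C)(C)C(C)(C)C)[C@](C)([C@@H](O[Si](C)(C)C(C)(C)C)C#C/C(CO[Si](C)(C)C(C)(C)C)=C\I)[C@H]1C(=O)O
F6 | step 18 | C9 acyl imidazole | C=C1CC[C@H](O[Si](C)(C)C(C)(C)C)[C@](C)([C@@H](O[Si](C)(C)C(C)(C)C)C#C/C(CO[Si](C)(C)C(C)(C)C)=C\I)[C@H]1C(=O)n2ccnc2
F7 | step 18 | C9 keto lactone (28 with C9 ketone) | C=C1CC[C@H](O[Si](C)(C)C(C)(C)C)[C@](C)([C@@H](O[Si](C)(C)C(C)(C)C)C#C/C(CO[Si](C)(C)C(C)(C)C)=C\I)[C@H]1C(=O)[C@@]2(O[Si](CC)(CC)CC)C(=O)OC[C@@H]2C
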